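**Retrosynthetic overview**

1. Target 26 ⇐ 25 by diimide saturation of the cyclopentene C2=C3; 25 ⇐ aldehyde 22 by Wittig olefination and in-situ [3,3] (Cope) shift, which moves the lactone from C3 to C1, sets the side-chain stereocentre and creates the ylidene butenolide.
2. 22 ⇐ 19 by γ-formylation of the butenolide; 19 ⇐ spiro dienone 8 + silyloxyfuran 10 (Mukaiyama–Michael at C3, trans to the C4 methyl), then C1 enol triflate → C1=C2 and SeO2/Dess–Martin/CBS/acylation at C7.
3. 8 ⇐ IBX dehydrogenation of spiro ketone 7 ⇐ Diels–Alder reaction of isoprene with (S)-3-methyl-2-methylidenecyclopentanone 5 (from cyclopent-2-enone by asymmetric conjugate methylation and Mannich trapping).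
4. Ring order: cyclopentane (bought as cyclopentenone) → cyclohexene and spiro centre (Diels–Alder) → butenolide ring (brought in intact as 10; its exocyclic C=C is formed in the key step).
5. Enabling feature: the 5-ylidenefuran-2(5H)-one is an enol ester whose exocyclic C=C lies between the oxygen-bearing ring carbon and the side-chain CH(CH3), and the cyclopentane carbon C1 bonded to that CH(CH3) has the unsubstituted C2–C3 pair beside it; the six atoms C3–C2–C1–CH(CH3)–CH=C(O) are the product array of an acyloxy-Cope shift of a C3-linked γ-propenyl butenolide.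

Key step: step 15

Remark (locants): spiro compounds are numbered as in the target: C1–C4 cyclopentane (C1 = carbonyl carbon, later the side-chain carbon; C4 = CH–CH3), C5 spiro, C6–C10 cyclohexene (C7 oxygenated, C8=C9, 8-methyl).
Remark (chemistry): the lactone γ-carbon in 11–23 and C7 in 14 are carried as both epimers and left undefined in the SMILES; the γ-carbon becomes sp2 in step 15 and C7 is fixed in step 10.

**Route**

Step 1
Reactants: 1 cyclopent-2-en-1-one
Product: 3 (2S,3S)-2-[(dimethylamino)methyl]-3-methylcyclopentan-1-one, via bromomagnesium enolate 2 (not isolated)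
Conditions: MeMgBr, CuBr·SMe2 (5 mol %), Josiphos-type ferrocenyl diphosphine (6 mol %, antipode selected for 3S), t-BuOMe, −75 °C; then Eschenmoser's salt, THF, −75 → 0 °C
Reagents that add atoms: methylmagnesium bromide C[Mg]Br; N,N-dimethylmethyleneiminium iodide (Eschenmoser's salt) C=[N+](C)C.[I-]
Why: Copper-catalysed asymmetric conjugate addition should set C3 under ligand control, and the regiodefined enolate is intercepted at C2 in a Mannich reaction anti to the new methyl group.

Step 2
Reactants: 3 (2S,3S)-2-[(dimethylamino)methyl]-3-methylcyclopentan-1-one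
Product: 5 (S)-3-methyl-2-methylidenecyclopentan-1-one, via trimethylammonium iodide 4 (not isolated)
Conditions: MeI, Et2O, rt; then aq. NaHCO3, CH2Cl2, rt; used at once
Reagents that add atoms: none
Why: Exhaustive N-methylation followed by E1cB (Hofmann-type) loss of trimethylamine should unmask the α-methylene ketone without touching the methyl-bearing stereocentre.

Step 3
Reactants: 5 (S)-3-methyl-2-methylidenecyclopentan-1-one; 6 isoprene
Product: 7 (4S,5R)-4,8-dimethylspiro[4.5]dec-8-en-1-one
Conditions: isoprene (5 equiv), Me2AlCl (0.2 equiv), CH2Cl2, −78 → −20 °C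
Reagents that add atoms: none
Why: Lewis-acid-catalysed Diels–Alder reaction with "para" orientation (diene methyl 1,4 to the carbonyl-bearing carbon); the diene should add to the face of the exocyclic alkene anti to the adjacent ring methyl group, which sets the spiro centre.

Step 4
Reactants: 7 (4S,5R)-4,8-dimethylspiro[4.5]dec-8-en-1-one
Product: 8 (4S,5R)-4,8-dimethylspiro[4.5]deca-2,8-dien-1-one
Conditions: IBX (2.5 equiv), DMSO/toluene, 70 °C
Reagents that add atoms: none
Why: IBX dehydrogenation of a ketone to its enone can only run towards C2–C3 because the other α-carbon is the quaternary spiro centre.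

Step 5
Reactants: 9 3-methylfuran-2(5H)-one
Product: 10 tert-butyldimethyl[(3-methylfuran-2-yl)oxy]silane
Conditions: TBSOTf, Et3N, CH2Cl2, 0 °C
Reagents that add atoms: tert-butyldimethylsilyl trifluoromethanesulfonate CC(C)(C)[Si](C)(C)OS(=O)(=O)C(F)(F)F
Why: Soft enolisation and O-silylation of the butenolide give the aromatic 2-silyloxyfuran, a γ-nucleophilic dienolate equivalent.

Step 6
Reactants: 8 (4S,5R)-4,8-dimethylspiro[4.5]deca-2,8-dien-1-one; 10 tert-butyldimethyl[(3-methylfuran-2-yl)oxy]silane
Product: 12 (3R,4S,5R)-4,8-dimethyl-3-(4-methyl-5-oxo-2,5-dihydrofuran-2-yl)spiro[4.5]dec-8-en-1-one, via silyl enol ether 11 (not isolated)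
Conditions: TBSOTf (10 mol %), CH2Cl2, −78 °C; then 1 M HCl, THF, 0 °C
Reagents that add atoms: none
Why: Vinylogous Mukaiyama–Michael addition in which the furan C5 attacks the enone β-carbon C3 from the face anti to the adjacent C4 methyl (trans addition to a 4-substituted cyclopentenone), which fixes C3; the lactone γ-carbon forms as both epimers.

Step 7
Reactants: 12 (3R,4S,5R)-4,8-dimethyl-3-(4-methyl-5-oxo-2,5-dihydrofuran-2-yl)spiro[4.5]dec-8-en-1-one
Product: 13 4,8-dimethyl-3-(4-methyl-5-oxo-2,5-dihydrofuran-2-yl)spiro[4.5]deca-1,8-dien-1-yl trifluoromethanesulfonate (ring stereocentres as in 12)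
Conditions: Tf2O, 2,6-di-tert-butyl-4-methylpyridine, CH2Cl2, 0 °C → rt
Reagents that add atoms: trifluoromethanesulfonic anhydride O=S(=O)(OS(=O)(=O)C(F)(F)F)C(F)(F)F
Why: O-triflation of the ketone and loss of the only available α-proton (C2) should give the enol triflate regiospecifically, and the hindered non-nucleophilic base leaves the acidic lactone γ-H untouched.

Step 8
Reactants: 13 4,8-dimethyl-3-(4-methyl-5-oxo-2,5-dihydrofuran-2-yl)spiro[4.5]deca-1,8-dien-1-yl trifluoromethanesulfonate
Product: 14 7-hydroxy-4,8-dimethyl-3-(4-methyl-5-oxo-2,5-dihydrofuran-2-yl)spiro[4.5]deca-1,8-dien-1-yl trifluoromethanesulfonate (both C7 epimers)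
Conditions: SeO2 (0.3 equiv), t-BuOOH (3 equiv), CH2Cl2, rt
Reagents that add atoms: tert-butyl hydroperoxide CC(C)(C)OO (terminal oxygen source; selenium dioxide O=[Se]=O is the catalytic oxygen-transfer agent)
Why: Riley allylic oxidation (ene reaction then [2,3]-shift) should take place at the ring CH2 on the more substituted end of the only electron-rich alkene, the enol triflate and butenolide C=C bonds being electron-poor.

Step 9
Reactants: 14 7-hydroxy-4,8-dimethyl-3-(4-methyl-5-oxo-2,5-dihydrofuran-2-yl)spiro[4.5]deca-1,8-dien-1-yl trifluoromethanesulfonate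
Product: 15 4,8-dimethyl-3-(4-methyl-5-oxo-2,5-dihydrofuran-2-yl)-7-oxospiro[4.5]deca-1,8-dien-1-yl trifluoromethanesulfonate
Conditions: Dess–Martin periodinane, CH2Cl2, rt
Reagents that add atoms: none
Why: Dess–Martin oxidation converges both C7 epimers to the 2-methylcyclohexenone needed for a reagent-controlled reduction.

Step 10
Reactants: 15 4,8-dimethyl-3-(4-methyl-5-oxo-2,5-dihydrofuran-2-yl)-7-oxospiro[4.5]deca-1,8-dien-1-yl trifluoromethanesulfonate
Product: 16 (7S)-7-hydroxy-4,8-dimethyl-3-(4-methyl-5-oxo-2,5-dihydrofuran-2-yl)spiro[4.5]deca-1,8-dien-1-yl trifluoromethanesulfonate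
Conditions: (R)-2-methyl-CBS-oxazaborolidine (0.2 equiv), BH3·SMe2, THF, −30 °C; MeOH quench
Reagents that add atoms: none
Why: Corey–Bakshi–Shibata reduction, in which the catalyst binds the ketone anti to the alkenyl (large) substituent and delivers hydride to one face, should give the (7S)-allylic alcohol irrespective of the remote spiro centre.

Step 11
Reactants: 16 (7S)-7-hydroxy-4,8-dimethyl-3-(4-methyl-5-oxo-2,5-dihydrofuran-2-yl)spiro[4.5]deca-1,8-dien-1-yl trifluoromethanesulfonate
Product: 17 5-[(7S)-7-hydroxy-4,8-dimethylspiro[4.5]deca-1,8-dien-3-yl]-3-methylfuran-2(5H)-one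
Conditions: Pd(OAc)2 (5 mol %), PPh3 (10 mol %), HCO2H, Et3N, DMF, 60 °C
Reagents that add atoms: none
Why: Palladium-catalysed formate reduction of the enol triflate (oxidative addition, formate-to-hydride exchange, reductive elimination) should leave the C1=C2 alkene, and the free allylic alcohol is not ionised.

Step 12
Reactants: 17 5-[(7S)-7-hydroxy-4,8-dimethylspiro[4.5]deca-1,8-dien-3-yl]-3-methylfuran-2(5H)-one; 18 3-phenylpropanoyl chloride
Product: 19 (7S)-4,8-dimethyl-3-(4-methyl-5-oxo-2,5-dihydrofuran-2-yl)spiro[4.5]deca-1,8-dien-7-yl 3-phenylpropanoate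
Conditions: pyridine, DMAP (cat.), CH2Cl2, 0 °C → rt
Reagents that add atoms: none
Why: DMAP-catalysed acylation of the secondary allylic alcohol proceeds with retention at C7.

Step 13
Reactants: 19 (7S)-4,8-dimethyl-3-(4-methyl-5-oxo-2,5-dihydrofuran-2-yl)spiro[4.5]deca-1,8-dien-7-yl 3-phenylpropanoate
Product: 21 (7S)-3-[2-(dimethoxymethyl)-4-methyl-5-oxo-2,5-dihydrofuran-2-yl]-4,8-dimethylspiro[4.5]deca-1,8-dien-7-yl 3-phenylpropanoate, via silyloxyfuran 20 (not isolated)
Conditions: TBSOTf (1.3 equiv), Et3N (1.1 equiv), CH2Cl2, 0 °C; then HC(OMe)3, −78 → 0 °C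
Reagents that add atoms: trimethyl orthoformate COC(OC)OC
Why: One-pot silyl dienol ether formation and vinylogous Mukaiyama addition to the dimethoxycarbenium ion (from the orthoester and the excess silyl triflate) at the substituted furan C5 should create the quaternary lactone carbon, either configuration being acceptable.

Step 14
Reactants: 21 (7S)-3-[2-(dimethoxymethyl)-4-methyl-5-oxo-2,5-dihydrofuran-2-yl]-4,8-dimethylspiro[4.5]deca-1,8-dien-7-yl 3-phenylpropanoate
Product: 22 (7S)-3-(2-formyl-4-methyl-5-oxo-2,5-dihydrofuran-2-yl)-4,8-dimethylspiro[4.5]deca-1,8-dien-7-yl 3-phenylpropanoate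
Conditions: LiBF4, MeCN/H2O (98:2), 60 °C
Reagents that add atoms: water O
Why: Mild Lewis-acid-assisted acetal hydrolysis should free the non-enolisable aldehyde without ionising the allylic ester.

Step 15
Reactants: 22 (7S)-3-(2-formyl-4-methyl-5-oxo-2,5-dihydrofuran-2-yl)-4,8-dimethylspiro[4.5]deca-1,8-dien-7-yl 3-phenylpropanoate
Product: 25 (1R,4S,5S,7S)-4,8-dimethyl-1-{(2S)-1-[(2Z)-4-methyl-5-oxofuran-2(5H)-ylidene]propan-2-yl}spiro[4.5]deca-2,8-dien-7-yl 3-phenylpropanoate, via (Z)-propenyl lactone 23 (not isolated), via (E)-ylidene isomer 24 (not isolated)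
Conditions: EtPPh3Br, KHMDS, THF, −78 → 0 °C; then toluene, 110 °C; then I2 (5 mol %), visible light, rt
Reagents that add atoms: ethyltriphenylphosphonium bromide CC[P+](c1ccccc1)(c1ccccc1)c1ccccc1.[Br-] (delivers CH3CH= as its ylide)
Why: The salt-free Wittig reaction of the non-enolisable aldehyde gives the (Z)-prop-1-enyl lactone 23, a 3-acyloxy-1,5-diene (propenyl C=C, lactone γ-carbon, C3, C2=C1) that on heating undergoes a thermal [3,3]-sigmatropic Cope rearrangement in which the γ-carbon–C3 bond breaks, the propenyl terminus bonds to C1, the ring alkene moves to C2=C3 and the γ-carbon becomes the exocyclic enol-ester carbon; the closest known reactions are the Cope rearrangement of allyl-substituted butenolides and the acyloxy-Cope rearrangement of 3-acyloxy-1,5-dienes. No ring is closed, the bond being made through a six-membered chair array, and the shift is driven by loss of the crowded quaternary γ-carbon and gain of the conjugated ylidene lactone. The ring stereocentre C1 follows from the suprafacial course across the cyclopentene: the new bond appears on the face that carried the lactone at C3 (fixed trans to the C4 methyl in step 6), which is the hindered face syn to C10 that an intermolecular reagent would avoid. The side-chain stereocentre follows from the chair together with the (Z)-alkene, whose methyl group sits pseudo-axial and anti to the spiro carbon across the forming bond, whereas the boat would eclipse it with the spiro carbon; both γ-carbon epimers should therefore give the same (S) centre and differ only in the geometry of the new enol ester. The selectivity needed is for the shift through the propenyl group over the one through the butenolide C=C, which would have to join the methyl-bearing α-carbon of the lactone to the neopentyl C1 and is reversible, and for the (Z)-ylidene lactone, which the iodine-catalysed equilibration of the (E) isomer 24 secures as the more stable isomer.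

Step 16
Reactants: 25 (1R,4S,5S,7S)-4,8-dimethyl-1-{(2S)-1-[(2Z)-4-methyl-5-oxofuran-2(5H)-ylidene]propan-2-yl}spiro[4.5]deca-2,8-dien-7-yl 3-phenylpropanoate
Product: 26 (1R,4S,5S,7S)-4,8-dimethyl-1-{(2S)-1-[(2Z)-4-methyl-5-oxofuran-2(5H)-ylidene]propan-2-yl}spiro[4.5]dec-8-en-7-yl 3-phenylpropanoate
Conditions: 2-nitrobenzenesulfonyl hydrazide, Et3N, CH2Cl2, rt
Reagents that add atoms: none
Why: Diimide reduction (concerted syn transfer of H2) should be fastest for the cis-disubstituted cyclopentene and much slower for the trisubstituted cyclohexene and the trisubstituted, conjugated C=C bonds of the ylidene lactone; no stereocentre is affected.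

**Compound list**

1 | cyclopent-2-en-1-one | O=C1C=CCC1 | starting material
2 | bromomagnesium (S)-3-methylcyclopent-1-en-1-olate | C[C@H]1CCC(O[Mg]Br)=C1 | intermediate (not isolated)
3 | (2S,3S)-2-[(dimethylamino)methyl]-3-methylcyclopentan-1-one | O=C1CC[C@H](C)[C@H]1CN(C)C | intermediate
4 | trimethyl{[(1S,2S)-2-methyl-5-oxocyclopentyl]methyl}ammonium iodide | O=C1CC[C@H](C)[C@H]1C[N+](C)(C)C.[I-] | intermediate (not isolated)
5 | (S)-3-methyl-2-methylidenecyclopentan-1-one | O=C1CC[C@H](C)C1=C | intermediate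
6 | isoprene (2-methylbuta-1,3-diene) | C=CC(C)=C | starting material
7 | (4S,5R)-4,8-dimethylspiro[4.5]dec-8-en-1-one | O=C1CC[C@H](C)[C@@]12CC=C(C)CC2 | intermediate
8 | (4S,5R)-4,8-dimethylspiro[4.5]deca-2,8-dien-1-one | O=C1C=C[C@H](C)[C@@]12CC=C(C)CC2 | intermediate
9 | 3-methylfuran-2(5H)-one | CC1=CCOC1=O | starting material
10 | tert-butyldimethyl[(3-methylfuran-2-yl)oxy]silane | Cc1ccoc1O[Si](C)(C)C(C)(C)C | intermediate
11 | C1 tert-butyldimethylsilyl enol ether of 12 (C1=C2) | CC(C)(C)[Si](C)(C)OC1=C[C@@H](C3OC(=O)C(C)=C3)[C@H](C)[C@@]12CC=C(C)CC2 | intermediate (not isolated)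
12 | (3R,4S,5R)-4,8-dimethyl-3-(4-methyl-5-oxo-2,5-dihydrofuran-2-yl)spiro[4.5]dec-8-en-1-one (both epimers at the lactone carbon) | O=C1C[C@@H](C3OC(=O)C(C)=C3)[C@H](C)[C@@]12CC=C(C)CC2 | intermediate
13 | 4,8-dimethyl-3-(4-methyl-5-oxo-2,5-dihydrofuran-2-yl)spiro[4.5]deca-1,8-dien-1-yl trifluoromethanesulfonate (ring stereocentres as in 12) | O=S(=O)(OC1=C[C@@H](C3OC(=O)C(C)=C3)[C@H](C)[C@@]12CC=C(C)CC2)C(F)(F)F | intermediate
14 | 7-hydroxy derivative of 13 (both C7 epimers) | O=S(=O)(OC1=C[C@@H](C3OC(=O)C(C)=C3)[C@H](C)[C@@]12CC=C(C)C(O)C2)C(F)(F)F | intermediate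
15 | 7-oxo derivative of 13 (2-methylcyclohex-2-enone) | O=S(=O)(OC1=C[C@@H](C3OC(=O)C(C)=C3)[C@H](C)[C@@]12CC=C(C)C(=O)C2)C(F)(F)F | intermediate
16 | (7S)-7-hydroxy derivative of 13 | O=S(=O)(OC1=C[C@@H](C3OC(=O)C(C)=C3)[C@H](C)[C@@]12CC=C(C)[C@@H](O)C2)C(F)(F)F | intermediate
17 | 5-[(7S)-7-hydroxy-4,8-dimethylspiro[4.5]deca-1,8-dien-3-yl]-3-methylfuran-2(5H)-one (C3 substituent trans to 4-methyl) | C1=C[C@@H](C3OC(=O)C(C)=C3)[C@H](C)[C@@]12CC=C(C)[C@@H](O)C2 | intermediate
18 | 3-phenylpropanoyl chloride | O=C(Cl)CCc1ccccc1 | starting material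
19 | (7S)-4,8-dimethyl-3-(4-methyl-5-oxo-2,5-dihydrofuran-2-yl)spiro[4.5]deca-1,8-dien-7-yl 3-phenylpropanoate | C1=C[C@@H](C3OC(=O)C(C)=C3)[C@H](C)[C@@]12CC=C(C)[C@@H](OC(=O)CCc3ccccc3)C2 | intermediate
20 | (7S)-3-{5-[(tert-butyldimethylsilyl)oxy]-4-methylfuran-2-yl}-4,8-dimethylspiro[4.5]deca-1,8-dien-7-yl 3-phenylpropanoate | C1=C[C@@H](c3oc(O[Si](C)(C)C(C)(C)C)c(C)c3)[C@H](C)[C@@]12CC=C(C)[C@@H](OC(=O)CCc3ccccc3)C2 | intermediate (not isolated)
21 | (7S)-3-[2-(dimethoxymethyl)-4-methyl-5-oxo-2,5-dihydrofuran-2-yl]-4,8-dimethylspiro[4.5]deca-1,8-dien-7-yl 3-phenylpropanoate | C1=C[C@@H](C3(C(OC)OC)OC(=O)C(C)=C3)[C@H](C)[C@@]12CC=C(C)[C@@H](OC(=O)CCc3ccccc3)C2 | intermediate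
22 | (7S)-3-(2-formyl-4-methyl-5-oxo-2,5-dihydrofuran-2-yl)-4,8-dimethylspiro[4.5]deca-1,8-dien-7-yl 3-phenylpropanoate | C1=C[C@@H](C3(C=O)OC(=O)C(C)=C3)[C@H](C)[C@@]12CC=C(C)[C@@H](OC(=O)CCc3ccccc3)C2 | intermediate
23 | (7S)-4,8-dimethyl-3-{4-methyl-5-oxo-2-[(Z)-prop-1-enyl]-2,5-dihydrofuran-2-yl}spiro[4.5]deca-1,8-dien-7-yl 3-phenylpropanoate | C1=C[C@@H](C3(/C=C\C)OC(=O)C(C)=C3)[C@H](C)[C@@]12CC=C(C)[C@@H](OC(=O)CCc3ccccc3)C2 | intermediate (not isolated)
24 | (E)-ylidene isomer of 25 | CC1=C/C(=C\[C@@H](C)[C@H]2C=C[C@H](C)[C@@]23CC=C(C)[C@@H](OC(=O)CCc2ccccc2)C3)OC1=O | intermediate (not isolated)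
25 | (1R,4S,5S,7S)-4,8-dimethyl-1-{(2S)-1-[(2Z)-4-methyl-5-oxofuran-2(5H)-ylidene]propan-2-yl}spiro[4.5]deca-2,8-dien-7-yl 3-phenylpropanoate | CC1=C/C(=C/[C@@H](C)[C@H]2C=C[C@H](C)[C@@]23CC=C(C)[C@@H](OC(=O)CCc2ccccc2)C3)OC1=O | intermediate
26 | (1R,4S,5S,7S)-4,8-dimethyl-1-{(2S)-1-[(2Z)-4-methyl-5-oxofuran-2(5H)-ylidene]propan-2-yl}spiro[4.5]dec-8-en-7-yl 3-phenylpropanoate | CC1=C/C(=C/[C@@H](C)[C@H]2CC[C@H](C)[C@@]23CC=C(C)[C@@H](OC(=O)CCc2ccccc2)C3)OC1=O | target

**Step count**

Total: 16 steps. Longest linear sequence: 15 steps (steps 1–4 and 6–16); step 5 is a one-step branch.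

**Steps most likely to fail**

Step 15. The thermal shift may need a temperature at which the weak γ-carbon–C3 bond breaks homolytically, so that the two allylic radicals recombine without regio- or stereocontrol; part of the material may also pass through a boat array and erode the side-chain configuration. The fallback runs the rearrangement as a charge-accelerated (anionic oxy-Cope) reaction at or below room temperature. It sets out from aldehyde 22: the Wittig reaction is worked up cold and (Z)-propenyl lactone 23 is isolated. Aqueous KOH in THF opens the lactone and removes the 3-phenylpropanoate, giving potassium (2Z,5Z)-4-hydroxy-4-[(7S)-7-hydroxy-4,8-dimethylspiro[4.5]deca-1,8-dien-3-yl]-2-methylhepta-2,5-dienoate F1. KH and 18-crown-6 in THF convert F1 into the tertiary alkoxide, whose [3,3] shift through the same chair gives, after acidification, the 4-oxo acid that closes to 5-hydroxy-5-{(2R)-2-[(1S,4S,5S,7S)-7-hydroxy-4,8-dimethylspiro[4.5]deca-2,8-dien-1-yl]propyl}-3-methylfuran-2(5H)-one F2. Acid chloride 18 with Et3N and DMAP acylates both the C7 hydroxyl and the lactol hydroxyl, the lactol ester eliminates to the ylidene lactone, and the iodine equilibration should then give 25, where the route is rejoined.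

Step 16. Diimide may also attack the exocyclic enol-ester double bond of the cross-conjugated lactone, or react too slowly with a ring alkene flanked by two branched carbons, so that over-reduction competes. The fallback moves the saturation in front of the formation of the enol lactone. It sets out from 23 (isolated as above) and follows the anionic route through F1 to hydroxy lactone F2, in which the only conjugated alkene is the trisubstituted butenolide C=C. Diimide reduction of F2 should give 5-hydroxy-5-{(2R)-2-[(1R,4S,5S,7S)-7-hydroxy-4,8-dimethylspiro[4.5]dec-8-en-1-yl]propyl}-3-methylfuran-2(5H)-one F4. Acylation and elimination of F4 with 18, Et3N and DMAP, followed by the iodine equilibration, should give target 26 directly.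

Step 14. Hydrolysis of the hindered α-acyloxy neopentyl acetal may be slow, and acid-induced ionisation of the allylic ester may take over when the conditions are forced. The fallback brings in the one-carbon unit at the alcohol oxidation level, so that no acetal has to be cleaved. It sets out from ester 19: silyloxyfuran 20 is isolated after a non-aqueous work-up and hydroxymethylated at the furan C5 with aqueous formaldehyde and Sc(OTf)3 in THF (Mukaiyama aldol in aqueous medium). This should give (7S)-3-[2-(hydroxymethyl)-4-methyl-5-oxo-2,5-dihydrofuran-2-yl]-4,8-dimethylspiro[4.5]deca-1,8-dien-7-yl 3-phenylpropanoate F3. Dess–Martin oxidation of F3 gives aldehyde 22, where the route is rejoined.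

**Further compounds**

F1 | step 15 | potassium (2Z,5Z)-4-hydroxy-4-[(7S)-7-hydroxy-4,8-dimethylspiro[4.5]deca-1,8-dien-3-yl]-2-methylhepta-2,5-dienoate | C1=C[C@@H](C(O)(/C=C\C)/C=C(C)\C(=O)[O-])[C@H](C)[C@@]12CC=C(C)[C@@H](O)C2.[K+]
F2 | step 15 | 5-hydroxy-5-{(2R)-2-[(1S,4S,5S,7S)-7-hydroxy-4,8-dimethylspiro[4.5]deca-2,8-dien-1-yl]propyl}-3-methylfuran-2(5H)-one | CC1=CC(O)(C[C@@H](C)[C@H]2C=C[C@H](C)[C@@]23CC=C(C)[C@@H](O)C3)OC1=O
F3 | step 14 | (7S)-3-[2-(hydroxymethyl)-4-methyl-5-oxo-2,5-dihydrofuran-2-yl]-4,8-dimethylspiro[4.5]deca-1,8-dien-7-yl 3-phenylpropanoate | C1=C[C@@H](C3(CO)OC(=O)C(C)=C3)[C@H](C)[C@@]12CC=C(C)[C@@H](OC(=O)CCc3ccccc3)C2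
F4 | step 16 | 5-hydroxy-5-{(2R)-2-[(1R,4S,5S,7S)-7-hydroxy-4,8-dimethylspiro[4.5]dec-8-en-1-yl]propyl}-3-methylfuran-2(5H)-one | CC1=CC(O)(C[C@@H](C)[C@H]2CC[C@H](C)[C@@]23CC=C(C)[C@@H](O)C3)OC1=O
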